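Each butyrolactone has a tertiary carbinol carbon Cα (bearing OH, the lactone C=O and the CH2 of ring B or ring D). Next to it sits the methine Cβ (bearing the ring OCH2 and the CH2 of ring A or ring C). This vicinal pair is the imprint of a trisubstituted 2,3-epoxy alcohol opened at its CH carbon. The route therefore forms both Cβ–C(H2O) bonds in one operation. A vinyl cuprate inverts the two epoxide methines of a tetra-O-benzyl, bis-O-silyl (2S,3R,2'S,3'R)-bis-epoxide built on the B–C biaryl, and both Cα–O bonds stay intact. Each vinyl group later becomes the ring CH2O, and each CH2OSi arm becomes the lactone carbonyl.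

Key step: step 16

Remark: 1, 5 and 9 are taken as catalogue compounds (otherwise reached from vanillin by routine benzylation, reduction or persulfate coupling). Enol ethers 3 and 12–16 are E/Z mixtures and phosphonates 8 and 15 are racemic at the P-bearing carbon, which does not matter because these elements disappear later. Half 1 means rings A/B and half 2 means rings C/D.

Step 1
Reactants: 1 4-benzyloxy-3-methoxybenzaldehyde (O-benzylvanillin); 2 (methoxymethyl)triphenylphosphonium chloride
Product: 3 1-benzyloxy-2-methoxy-4-(2-methoxyethenyl)benzene (E/Z mixture)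
Conditions: 2 (1.3 equiv), KOtBu (1.3 equiv), THF, 0 °C → rt
Reagents that add atoms: none
Why: Wittig methoxymethylenation of a non-enolisable aromatic aldehyde is a routine one-carbon homologation, and the E/Z mixture is irrelevant because both isomers hydrolyse to the same aldehyde.

Step 2
Reactants: 3 enol ether
Product: 4 (4-benzyloxy-3-methoxyphenyl)acetaldehyde (ring A fragment)
Conditions: 2 M aq. HCl, THF, 60 °C; used crude at once
Reagents that add atoms: water, O
Why: Acid-catalysed enol ether hydrolysis (protonation at the benzylic carbon, hydration of the oxocarbenium ion, loss of methanol) should release the arylacetaldehyde, which is not stored because it enolises and self-condenses.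

Step 3
Reactants: 5 (4-benzyloxy-3-methoxyphenyl)methanol (O-benzylvanillyl alcohol)
Product: 6 1-benzyloxy-4-(chloromethyl)-2-methoxybenzene
Conditions: SOCl2 (1.2 equiv), CH2Cl2, 0 °C
Reagents that add atoms: thionyl chloride, O=S(Cl)Cl
Why: Chlorodehydroxylation of an electron-rich benzylic alcohol via its chlorosulfite is fast at 0 °C, and both aryl ethers are inert to it.

Step 4
Reactants: 6 benzylic chloride; 7 methyl bis(2,2,2-trifluoroethoxy)phosphorylacetate
Product: 8 methyl 3-(4-benzyloxy-3-methoxyphenyl)-2-[bis(2,2,2-trifluoroethoxy)phosphoryl]propanoate (racemic, ring D fragment)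
Conditions: 7 (1.5 equiv), NaH (1.4 equiv), NaI (10 mol%), THF/DMF, 0 °C → rt
Reagents that add atoms: none
Why: SN2 C-alkylation of the sodiated phosphonoacetate by a very reactive p-alkoxybenzyl halide (iodide-catalysed) should give the α-substituted Still–Gennari reagent, with excess 7 suppressing double alkylation and the racemic P-bearing centre being lost in step 12.

Step 5
Reactants: 9 divanillin (6,6'-dihydroxy-5,5'-dimethoxybiphenyl-3,3'-dicarbaldehyde)
Product: 10 6,6'-bis(benzyloxy)-5,5'-dimethoxybiphenyl-3,3'-dicarbaldehyde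
Conditions: BnBr (2.5 equiv), K2CO3 (3 equiv), DMF, 70 °C
Reagents that add atoms: benzyl bromide, BrCc1ccccc1
Why: Double Williamson etherification of two acidic phenols installs a group that tolerates base, hydride, peroxide, cuprate, fluoride and the later oxidants and leaves in a single hydrogenolysis.

Step 6
Reactants: 10 dialdehyde
Product: 11 6,6'-bis(benzyloxy)-3'-(hydroxymethyl)-5,5'-dimethoxybiphenyl-3-carbaldehyde (CH2OH on ring B, CHO on ring C)
Conditions: NaBH4 (0.3 equiv), THF/MeOH, −20 °C; 1 M HCl quench; chromatography, recovered 10 recycled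
Reagents that add atoms: none
Why: Sub-stoichiometric borohydride reduction desymmetrises the dialdehyde statistically because the formyl groups sit on electronically independent rings, the three components differ strongly in polarity, and over-reduced diol can be returned to 10 with MnO2.

Step 7
Reactants: 11 hydroxy aldehyde; 2 (methoxymethyl)triphenylphosphonium chloride
Product: 12 [6,6'-bis(benzyloxy)-5,5'-dimethoxy-3'-(2-methoxyethenyl)biphenyl-3-yl]methanol (E/Z mixture; enol ether on ring C)
Conditions: 2 (2.5 equiv), KOtBu (2.5 equiv), THF, 0 °C → rt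
Reagents that add atoms: none
Why: Wittig methoxymethylenation with excess ylide (one equivalent is spent on the hydroxyl proton) masks the future ring C acetaldehyde as a base- and hydride-stable enol ether.

Step 8
Reactants: 12 benzylic alcohol
Product: 14 ring B chloromethyl biaryl carrying the ring C enol ether, via benzylic mesylate 13 (not isolated)
Conditions: MsCl (1.3 equiv), Et3N (2 equiv), LiCl (5 equiv), THF/DMF, 0 °C → rt
Reagents that add atoms: methanesulfonyl chloride, CS(=O)(=O)Cl (atoms kept only in 13); lithium chloride, [Li+].[Cl-]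
Why: Mesylation followed by in situ SN2 chloride exchange turns the p-alkoxybenzylic alcohol into its chloride under constantly basic conditions, so the acid-labile enol ether is not touched.

Step 9
Reactants: 14 benzylic chloride; 7 methyl bis(2,2,2-trifluoroethoxy)phosphorylacetate
Product: 15 methyl 2-[bis(2,2,2-trifluoroethoxy)phosphoryl]-3-(ring B)propanoate of the biaryl (racemic; ring C enol ether retained)
Conditions: 7 (1.5 equiv), NaH (1.4 equiv), NaI (10 mol%), THF/DMF, 0 °C → rt
Reagents that add atoms: none
Why: The same SN2 phosphonate alkylation as in step 4 applies, the enol ether is inert to the stabilised carbanion, and the racemic centre vanishes in step 10.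

Step 10
Reactants: 15 biaryl phosphonate; 4 ring A acetaldehyde
Product: 16 methyl (Z)-4-(4-benzyloxy-3-methoxyphenyl)-2-[(ring B)methyl]but-2-enoate of the biaryl (ring C enol ether retained)
Conditions: KN(SiMe3)2 (0.98 equiv), 18-crown-6 (4 equiv), THF, −78 °C; then 4 (1.3 equiv)
Reagents that add atoms: none
Why: In the Still–Gennari olefination the electron-poor bis(trifluoroethyl) phosphonate with a dissociated potassium ion eliminates fast from the kinetic adduct, which should give the (Z)-trisubstituted enoate (ring A CH2 cis to CO2Me), and a slight deficit of base avoids enolisation of 4 and γ-deprotonation of the product.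

Step 11
Reactants: 16 enoate enol ether
Product: 17 the same (Z)-enoate with CH2CHO on ring C
Conditions: 2 M aq. HCl, THF, 50 °C; used crude at once
Reagents that add atoms: water, O
Why: Acid-catalysed enol ether hydrolysis as in step 2 should unmask the second arylacetaldehyde, while the methyl ester, the Z-olefin and the benzyl ethers are stable to dilute acid over the short reaction time.

Step 12
Reactants: 17 aldehyde; 8 ring D phosphonate
Product: 18 bis[(Z)-enoate]: half 1 ArA-CH2-CH=C(CO2Me)-CH2-ArB, half 2 ArC-CH2-CH=C(CO2Me)-CH2-ArD, each β-CH2 cis to its CO2Me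
Conditions: 8 (1.4 equiv), KN(SiMe3)2 (1.3 equiv), 18-crown-6 (4 equiv), THF, −78 °C; then 17
Reagents that add atoms: none
Why: A second Still–Gennari olefination under the same kinetic control should set the second Z-olefin, and because all base is consumed in pre-forming the stabilised carbanion the acidic γ-CH2 of the first enoate is left alone.

Step 13
Reactants: 18 bis-enoate
Product: 19 bis[(Z)-allylic alcohol] (each CO2Me replaced by CH2OH)
Conditions: iBu2AlH (5 equiv), CH2Cl2, −78 °C; aq. potassium sodium tartrate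
Reagents that add atoms: none
Why: 1,2-Reduction of conjugated esters with iBu2AlH gives allylic alcohols without conjugate reduction or change of olefin geometry.

Step 14
Reactants: 19 bis(allylic alcohol); 20 L-(+)-diethyl tartrate (chiral ligand, adds no atoms)
Product: 21 (2S,3R,2'S,3'R)-bis(2,3-epoxy alcohol): each oxirane C2 bears CH2OH and the α-CH2Ar, each C3 bears H and the β-CH2Ar cis to CH2OH
Conditions: Ti(OiPr)4 (0.5 equiv), 20 (0.6 equiv), tBuOOH (5 equiv, decane), 4 Å MS, CH2Cl2, −20 °C; cold aq. NaOH/brine work-up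
Reagents that add atoms: tert-butyl hydroperoxide, CC(C)(C)OO
Why: The Katsuki–Sharpless epoxidation transfers oxygen syn-stereospecifically within the titanium–(R,R)-tartrate–alkoxide complex to the face that makes C2 S (the sense known for nerol-type Z-allylic alcohols, hence 2S,3R), so all four centres are set by the reagent and a wrongly set half appears as a separable diastereomer (Horeau-type upgrading).

Step 15
Reactants: 21 bis(epoxy alcohol)
Product: 22 bis(tert-butyldimethylsilyl ether) of 21, (2S,3R,2'S,3'R)
Conditions: TBSCl (2.6 equiv), imidazole (5 equiv), DMF, rt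
Reagents that add atoms: tert-butyldimethylsilyl chloride, CC(C)(C)[Si](C)(C)Cl
Why: Imidazole-promoted silylation of the two primary alcohols is mild enough for the oxiranes and removes the free hydroxyl that could trigger Payne migration or consume organometallic reagent in the next step.

Step 16
Reactants: 22 bis-silyl bis-epoxide; 23 vinylmagnesium bromide
Product: 24 bis(tertiary alcohol) with a vinyl group on each Cβ (αR,βR in both halves; CH2OTBS retained)
Conditions: 23 (8 equiv), CuBr·SMe2 (4 equiv), THF/Me2S, −40 °C; then 22, −40 → 0 °C; aq. NH4Cl/NH3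
Reagents that add atoms: none
Why: The bromomagnesium divinylcuprate (monovalent copper) attacks each epoxide CH carbon collinearly with, and opposite to, its C–O bond while Mg2+ holds the departing oxygen, and the resulting trivalent alkyl(vinyl)copper species collapses by reductive elimination to the Cβ–vinyl bond. The closest known reaction type is the SN2 opening of trisubstituted 2,3-epoxy alcohol ethers at their less substituted carbon by Grignard-derived cuprates, used here twice in one flask at two remote, non-interacting sites. No ring is closed; two oxiranes open and two skeletal C–C bonds form. Each new Cβ centre arises by inversion of the (3R)-oxirane carbon fixed by the titanium–tartrate epoxidation of the Z-olefin, so vinyl ends anti to oxygen, whereas the Cα–O bond is never broken and Cα keeps its geometry (2S becomes R only through a change in CIP ranking). The step needs regioselectivity for CH over the fully substituted carbon, which the neopentyl-like shielding of that carbon by CH2OSi and CH2Ar secures, and the silyl ether excludes Payne migration and alkoxide-directed pathways. A weakly basic cuprate at low temperature without BF3-type activators is chosen so that ionisation at the tertiary carbon, participation of the p-alkoxyaryl rings and elimination towards the styrene stay suppressed.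

Step 17
Reactants: 24 bis-silyl ether
Product: 25 tetraol (each half a primary/tertiary 1,2-diol; vinyl groups retained; αR,βR)
Conditions: Bu4NF (3 equiv), THF, 0 °C → rt
Reagents that add atoms: none
Why: Fluoride-driven desilylation (strong Si–F bond) frees both primary alcohols without affecting olefins, benzyl ethers or stereocentres, and would also remove any silyl group that had migrated to the tertiary oxygen.

Step 18
Reactants: 25 tetraol
Product: 26 bis(α-hydroxy aldehyde) (CH2OH → CHO on each Cα; αR,βR)
Conditions: SO3·pyridine (6 equiv), DMSO, Et3N, CH2Cl2, 0 °C; used crude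
Reagents that add atoms: none
Why: The Parikh–Doering (activated DMSO) oxidation converts only the primary alcohols, cannot oxidise the tertiary ones and, unlike hypervalent-iodine or periodate-type oxidants, does not cleave the 1,2-diol.

Step 19
Reactants: 26 bis(hydroxy aldehyde)
Product: 27 bis(α-hydroxy acid) (αR,βR; vinyl groups retained)
Conditions: NaClO2, NaH2PO4, 2-methyl-2-butene (excess), tBuOH/H2O, rt
Reagents that add atoms: sodium chlorite, [Na+].[O-]Cl=O
Why: The Pinnick oxidation takes aldehydes to acids under buffered conditions, and the large excess of the trisubstituted alkene scavenger traps hypochlorous acid before it reaches the vinyl groups or the electron-rich rings.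

Step 20
Reactants: 27 bis(hydroxy acid)
Product: 29 bis(γ-oxo acid) drawn open-chain (tautomer of its 5-hydroxylactone; αR and βS by CIP rank change with unchanged geometry), via bis(vicinal diol) 28 (not isolated)
Conditions: OsO4 (4 mol%), NaIO4 (8 equiv), 2,6-lutidine, dioxane/H2O, rt; used crude
Reagents that add atoms: osmium tetroxide, O=[Os](=O)(=O)=O (oxygen carrier); sodium periodate, [Na+].[O-]I(=O)(=O)=O (terminal oxygen source)
Why: Lemieux–Johnson cleavage removes the terminal CH2 of each monosubstituted olefin without harming the arenes (which ozone might attack), periodate cleaves only the new glycol because the tertiary OH is 1,3 to it and α-hydroxy acids react far more slowly, and lutidine buffering plus ring–chain tautomerism protect Cβ from epimerisation.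

Step 21
Reactants: 29 bis(oxo acid)
Product: 31 tetra-O-benzyl bis-lactone (3R,4R in both lactones), via bis(γ-hydroxy acid) 30 (not isolated)
Conditions: NaBH4, THF/MeOH, 0 °C; then 1 M HCl, rt
Reagents that add atoms: none
Why: Borohydride reduces the aldehyde (through the open form of the pseudo-acid) but not the carboxylate, and acidification triggers 5-exo-trig lactonisation of the primary γ-hydroxy acid, placing OH cis to the β-CH2Ar and the two CH2Ar groups trans as fixed in steps 14 and 16.

Step 22
Reactants: 31 tetra-O-benzyl bis-lactone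
Product: 32 target CNP0218652.1
Conditions: H2 (1 atm), 10% Pd/C, EtOAc/EtOH, rt
Reagents that add atoms: none
Why: Catalytic hydrogenolysis cleaves the four aryl benzyl ethers, while the lactone C–O bonds and the homobenzylic tertiary alcohols are not benzylic and remain untouched.

Compound list
1 | 4-benzyloxy-3-methoxybenzaldehyde | COc1cc(C=O)ccc1OCc1ccccc1 | starting material
2 | (methoxymethyl)triphenylphosphonium chloride | COC[P+](c1ccccc1)(c1ccccc1)c1ccccc1.[Cl-] | starting material
3 | 1-benzyloxy-2-methoxy-4-(2-methoxyethenyl)benzene (E/Z) | COC=Cc1ccc(OCc2ccccc2)c(OC)c1 | intermediate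
4 | (4-benzyloxy-3-methoxyphenyl)acetaldehyde | COc1cc(CC=O)ccc1OCc1ccccc1 | intermediate
5 | (4-benzyloxy-3-methoxyphenyl)methanol | COc1cc(CO)ccc1OCc1ccccc1 | starting material
6 | 1-benzyloxy-4-(chloromethyl)-2-methoxybenzene | COc1cc(CCl)ccc1OCc1ccccc1 | intermediate
7 | methyl bis(2,2,2-trifluoroethoxy)phosphorylacetate | COC(=O)CP(=O)(OCC(F)(F)F)OCC(F)(F)F | starting material
8 | ring D phosphonate (racemic) | COC(=O)C(Cc1ccc(OCc2ccccc2)c(OC)c1)P(=O)(OCC(F)(F)F)OCC(F)(F)F | intermediate
9 | divanillin | COc1cc(C=O)cc(-c2cc(C=O)cc(OC)c2O)c1O | starting material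
10 | di-O-benzyldivanillin | COc1cc(C=O)cc(-c2cc(C=O)cc(OC)c2OCc2ccccc2)c1OCc1ccccc1 | intermediate
11 | mono-reduced hydroxy aldehyde | COc1cc(CO)cc(-c2cc(C=O)cc(OC)c2OCc2ccccc2)c1OCc1ccccc1 | intermediate
12 | biaryl alcohol with ring C enol ether (E/Z) | COC=Cc1cc(OC)c(OCc2ccccc2)c(-c2cc(CO)cc(OC)c2OCc2ccccc2)c1 | intermediate
13 | benzylic mesylate of 12 | COC=Cc1cc(OC)c(OCc2ccccc2)c(-c2cc(COS(C)(=O)=O)cc(OC)c2OCc2ccccc2)c1 | intermediate
14 | benzylic chloride | COC=Cc1cc(OC)c(OCc2ccccc2)c(-c2cc(CCl)cc(OC)c2OCc2ccccc2)c1 | intermediate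
15 | biaryl phosphonate (racemic) | COC=Cc1cc(OC)c(OCc2ccccc2)c(-c2cc(CC(C(=O)OC)P(=O)(OCC(F)(F)F)OCC(F)(F)F)cc(OC)c2OCc2ccccc2)c1 | intermediate
16 | mono-(Z)-enoate with ring C enol ether | COc1cc(C/C=C(\C(=O)OC)Cc2cc(OC)c(OCc3ccccc3)c(-c3cc(C=COC)cc(OC)c3OCc3ccccc3)c2)ccc1OCc1ccccc1 | intermediate
17 | mono-(Z)-enoate with ring C acetaldehyde | COc1cc(C/C=C(\C(=O)OC)Cc2cc(OC)c(OCc3ccccc3)c(-c3cc(CC=O)cc(OC)c3OCc3ccccc3)c2)ccc1OCc1ccccc1 | intermediate
18 | bis[(Z)-enoate] | COc1cc(C/C=C(\C(=O)OC)Cc2cc(OC)c(OCc3ccccc3)c(-c3cc(C/C=C(\C(=O)OC)Cc4ccc(OCc5ccccc5)c(OC)c4)cc(OC)c3OCc3ccccc3)c2)ccc1OCc1ccccc1 | intermediate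
19 | bis[(Z)-allylic alcohol] | COc1cc(C/C=C(\CO)Cc2cc(OC)c(OCc3ccccc3)c(-c3cc(C/C=C(\CO)Cc4ccc(OCc5ccccc5)c(OC)c4)cc(OC)c3OCc3ccccc3)c2)ccc1OCc1ccccc1 | intermediate
20 | L-(+)-diethyl tartrate (2R,3R) | CCOC(=O)[C@H](O)[C@@H](O)C(=O)OCC | starting material
21 | (2S,3R,2'S,3'R)-bis(epoxy alcohol) | COc1cc(C[C@H]2O[C@]2(CO)Cc2cc(OC)c(OCc3ccccc3)c(-c3cc(C[C@H]4O[C@]4(CO)Cc4ccc(OCc5ccccc5)c(OC)c4)cc(OC)c3OCc3ccccc3)c2)ccc1OCc1ccccc1 | intermediate
22 | bis-TBS bis-epoxide (key-step precursor) | COc1cc(C[C@H]2O[C@]2(CO[Si](C)(C)C(C)(C)C)Cc2cc(OC)c(OCc3ccccc3)c(-c3cc(C[C@H]4O[C@]4(CO[Si](C)(C)C(C)(C)C)Cc4ccc(OCc5ccccc5)c(OC)c4)cc(OC)c3OCc3ccccc3)c2)ccc1OCc1ccccc1 | intermediate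
23 | vinylmagnesium bromide | C=C[Mg]Br | starting material
24 | bis(vinyl) bis(tertiary alcohol) (key-step product) | COc1cc(C[C@H](C=C)[C@@](O)(CO[Si](C)(C)C(C)(C)C)Cc2cc(OC)c(OCc3ccccc3)c(-c3cc(C[C@H](C=C)[C@@](O)(CO[Si](C)(C)C(C)(C)C)Cc4ccc(OCc5ccccc5)c(OC)c4)cc(OC)c3OCc3ccccc3)c2)ccc1OCc1ccccc1 | intermediate
25 | tetraol | COc1cc(C[C@H](C=C)[C@@](O)(CO)Cc2cc(OC)c(OCc3ccccc3)c(-c3cc(C[C@H](C=C)[C@@](O)(CO)Cc4ccc(OCc5ccccc5)c(OC)c4)cc(OC)c3OCc3ccccc3)c2)ccc1OCc1ccccc1 | intermediate
26 | bis(α-hydroxy aldehyde) | COc1cc(C[C@H](C=C)[C@@](O)(C=O)Cc2cc(OC)c(OCc3ccccc3)c(-c3cc(C[C@H](C=C)[C@@](O)(C=O)Cc4ccc(OCc5ccccc5)c(OC)c4)cc(OC)c3OCc3ccccc3)c2)ccc1OCc1ccccc1 | intermediate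
27 | bis(α-hydroxy acid) | COc1cc(C[C@H](C=C)[C@@](O)(C(=O)O)Cc2cc(OC)c(OCc3ccccc3)c(-c3cc(C[C@H](C=C)[C@@](O)(C(=O)O)Cc4ccc(OCc5ccccc5)c(OC)c4)cc(OC)c3OCc3ccccc3)c2)ccc1OCc1ccccc1 | intermediate
28 | bis(vicinal diol) (new carbinol centres unassigned) | COc1cc(C[C@H](C(O)CO)[C@@](O)(C(=O)O)Cc2cc(OC)c(OCc3ccccc3)c(-c3cc(C[C@H](C(O)CO)[C@@](O)(C(=O)O)Cc4ccc(OCc5ccccc5)c(OC)c4)cc(OC)c3OCc3ccccc3)c2)ccc1OCc1ccccc1 | intermediate
29 | bis(γ-oxo acid) (open form) | COc1cc(C[C@H](C=O)[C@@](O)(C(=O)O)Cc2cc(OC)c(OCc3ccccc3)c(-c3cc(C[C@H](C=O)[C@@](O)(C(=O)O)Cc4ccc(OCc5ccccc5)c(OC)c4)cc(OC)c3OCc3ccccc3)c2)ccc1OCc1ccccc1 | intermediate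
30 | bis(γ-hydroxy acid) | COc1cc(C[C@H](CO)[C@@](O)(C(=O)O)Cc2cc(OC)c(OCc3ccccc3)c(-c3cc(C[C@H](CO)[C@@](O)(C(=O)O)Cc4ccc(OCc5ccccc5)c(OC)c4)cc(OC)c3OCc3ccccc3)c2)ccc1OCc1ccccc1 | intermediate
31 | tetra-O-benzyl bis-lactone | COc1cc(C[C@@H]2COC(=O)[C@@]2(O)Cc2cc(OC)c(OCc3ccccc3)c(-c3cc(C[C@@H]4COC(=O)[C@@]4(O)Cc4ccc(OCc5ccccc5)c(OC)c4)cc(OC)c3OCc3ccccc3)c2)ccc1OCc1ccccc1 | intermediate
32 | CNP0218652.1 | COc1cc(C[C@@H]2COC(=O)[C@@]2(O)Cc2cc(OC)c(O)c(-c3cc(C[C@@H]4COC(=O)[C@@]4(O)Cc4ccc(O)c(OC)c4)cc(OC)c3O)c2)ccc1O | target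

Total step count: 22. Longest linear sequence: 18 steps (9 → 32, steps 5–22).

Steps most likely to fail

Step 16 (double cuprate opening).
- **What may go wrong:** The reaction may stall after the first opening because each CH carbon adjoins a quaternary centre. Magnesium halide may assist ionisation at the tertiary carbon, leading to halide capture or a 1,2-shift. Base may induce elimination towards the benzylic position.
- **Fallback:** Setting out from 22, the carbon arm is introduced as a slim sp nucleophile free of copper and magnesium halide. LiC≡CH·H2NCH2CH2NH2 in DMSO/THF at rt to 40 °C should open both oxiranes at the same CH carbons by plain SN2 inversion. This gives the bis(ethynyl) bis(tertiary alcohol) F1. Semihydrogenation (H2, Pd/CaCO3 poisoned with Pb(OAc)2, quinoline, EtOAc) then comes back to the route at 24.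

Step 14 (double asymmetric epoxidation).
- **What may go wrong:** Z-olefins carrying a further C2 substituent can show slow turnover and eroded facial selectivity. Titanium may also promote opening of the epoxy alcohol during long reaction times.
- **Fallback:** Setting out from 19, the hydroxyl-directed metal catalysis is given up. Both alcohols are silylated first (TBSCl, imidazole, DMF) to give the bis(allylic silyl ether) F2. F2 is then epoxidised by the dioxirane of the D-fructose-derived ketone (Shi epoxidation: KHSO5 as 2KHSO5·KHSO4·K2SO4, K2CO3, Bu4NHSO4, MeCN/dimethoxymethane/aq. Na2B4O7 buffer, 0 °C). In the spiro transition-state model the two CH2Ar groups form the trans pair of each trisubstituted olefin, which predicts the same (2S,3R) sense. The sequence comes back to the route at 22.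

Step 12 (second Still–Gennari olefination on the advanced aldehyde).
- **What may go wrong:** The arylacetaldehyde may enolise and self-condense. Base may move a double bond into conjugation with an aryl ring. Z-selectivity may be insufficient with the bulky α-substituted phosphonate.
- **Fallback:** Setting out from 17, the geometry is built by stepwise substitution.
  - Ramirez dibromo-olefination (CBr4, PPh3, CH2Cl2, 0 °C) gives the 1,1-dibromoalkene F3.
  - Chloride 6 is converted (Zn dust, LiCl, THF) into (4-benzyloxy-3-methoxybenzyl)zinc chloride F4.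
  - A trans-selective Negishi coupling (PdCl2(DPEphos) 3 mol%, THF, 0 °C → rt) replaces only the bromine trans to the ring C CH2 and gives the (Z)-bromoalkene F5.
  - Methoxycarbonylation with retention (Pd(OAc)2, dppf, CO 1 atm, MeOH, Et3N, DMF, 60 °C) comes back to the route at 18.

Further compounds
F1 | step 16 | bis(ethynyl) bis(tertiary alcohol), αR,βR in both halves | COc1cc(C[C@H](C#C)[C@@](O)(CO[Si](C)(C)C(C)(C)C)Cc2cc(OC)c(OCc3ccccc3)c(-c3cc(C[C@H](C#C)[C@@](O)(CO[Si](C)(C)C(C)(C)C)Cc4ccc(OCc5ccccc5)c(OC)c4)cc(OC)c3OCc3ccccc3)c2)ccc1OCc1ccccc1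
F2 | step 14 | bis(TBS ether) of bis[(Z)-allylic alcohol] 19 | COc1cc(C/C=C(\CO[Si](C)(C)C(C)(C)C)Cc2cc(OC)c(OCc3ccccc3)c(-c3cc(C/C=C(\CO[Si](C)(C)C(C)(C)C)Cc4ccc(OCc5ccccc5)c(OC)c4)cc(OC)c3OCc3ccccc3)c2)ccc1OCc1ccccc1
F3 | step 12 | 1,1-dibromoalkene from 17 | COc1cc(C/C=C(\C(=O)OC)Cc2cc(OC)c(OCc3ccccc3)c(-c3cc(CC=C(Br)Br)cc(OC)c3OCc3ccccc3)c2)ccc1OCc1ccccc1
F4 | step 12 | (4-benzyloxy-3-methoxybenzyl)zinc chloride | COc1cc(C[Zn]Cl)ccc1OCc1ccccc1
F5 | step 12 | (Z)-bromoalkene (Br cis to ring C CH2) | COc1cc(C/C=C(\C(=O)OC)Cc2cc(OC)c(OCc3ccccc3)c(-c3cc(C/C=C(\Br)Cc4ccc(OCc5ccccc5)c(OC)c4)cc(OC)c3OCc3ccccc3)c2)ccc1OCc1ccccc1
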